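Ring C is disconnected at C11–C12 (kaurane-type locants, see remark). The key step is a SmI2-mediated 6-endo ketyl–olefin cyclisation: the C9 aldehyde carbon (C11) of a tricyclic lactone is joined to the CH2 terminus (C12) of a 2-acetylallyl group on bridgehead C8, closing ring C and setting C11 and C13 in one operation. It exploits the 1,3-related C11 carbinol and C13 acyl-bearing methine of ring C and the trans-vicinal C8/C9 substituents of the cyclopentane. The precursor (ring A, cyclopentane, δ-lactone) comes from a titanocene-mediated radical coupling/aldol of a ring A epoxy aldehyde with a chiral butenolide; the acetyl group is finally carbonylated to the acrylate.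

Key step: step 11

Remark 1: Kaurane-type locants are used for all intermediates. Ring A is C1–C5 and C10 (C1 bears the acetoxy group, C4 the gem-dimethyl group). C6 is the cyclopentane carbinol, C7 the lactone carbonyl, C8 and C9 the ring-fusion carbons, C11 the ring C carbinol, C12 and C14 the ring C methylenes, C13 the ring C methine, C15–C17 the acrylate and C20 the lactone CH2.
Remark 2: (5S)-5-(d-Menthyloxy)furan-2(5H)-one (9), the enantiomer of the l-menthol-derived reagent, is taken as commercially available.
Remark 3: Compounds 2–5 are racemic; their SMILES show the enantiomer that is carried on.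

Step 1
Reactants: 1 4,4-dimethylcyclohex-2-en-1-one
Product: 4 rac-3-ethenyl-4,4-dimethyl-2-methylidenecyclohexan-1-one, via Mannich base 2 (not isolated), via ammonium iodide 3 (not isolated)
Conditions: CH2=CHMgBr, CuBr·SMe2 (10 mol%), THF, −40 °C; then Me2N=CH2+ I−, −40 °C → rt; then MeI, CH2Cl2; then NaHCO3 (aq), rt
Reagents that add atoms: vinylmagnesium bromide C=C[Mg]Br; N,N-dimethylmethyleneiminium iodide (Eschenmoser's salt) C[N+](C)=C.[I-]
Why: Copper-catalysed 1,4-addition of the vinyl Grignard reagent gives the C10 enolate regiospecifically, which is aminomethylated (Mannich reaction) and, after N-methylation, loses trimethylamine by E1cB elimination to the exocyclic enone; C5 is formed as a racemate.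

Step 2
Reactants: 4 rac-3-ethenyl-4,4-dimethyl-2-methylidenecyclohexan-1-one
Product: 5 rac-(1S,3R)-3-ethenyl-4,4-dimethyl-2-methylidenecyclohexan-1-ol
Conditions: NaBH4, CeCl3·7H2O, MeOH, −78 °C
Reagents that add atoms: none
Why: Luche 1,2-reduction, in which hydride should attack C1 anti to the C5 vinyl group (1,3-relationship across the methylidene carbon) and so give the cis-1,3 allylic alcohol.

Step 3
Reactants: 5 rac-(1S,3R)-3-ethenyl-4,4-dimethyl-2-methylidenecyclohexan-1-ol
Product: 6 (3S,4S,8R)-8-ethenyl-7,7-dimethyl-1-oxaspiro[2.5]octan-4-ol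
Conditions: Ti(OiPr)4 (0.2 equiv), diisopropyl tartrate (0.25 equiv, the enantiomer matched to the (3S,4S,8R) product being chosen by trial), t-BuOOH (0.5 equiv), 4 Å molecular sieves, CH2Cl2, −20 °C
Reagents that add atoms: tert-butyl hydroperoxide CC(C)(C)OO
Why: Sharpless kinetic resolution, in which the tartrate catalyst should epoxidise the (1S)-allylic alcohol faster and deliver oxygen syn to the hydroxyl, so that the epoxy alcohol is a single enantiomer (the C10 configuration is erased later).

Step 4
Reactants: 6 (3S,4S,8R)-8-ethenyl-7,7-dimethyl-1-oxaspiro[2.5]octan-4-ol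
Product: 7 (3S,4S,8R)-8-ethenyl-7,7-dimethyl-1-oxaspiro[2.5]octan-4-yl acetate
Conditions: Ac2O, Et3N, DMAP (cat.), CH2Cl2, 0 °C → rt
Reagents that add atoms: acetic anhydride CC(=O)OC(C)=O
Why: Standard DMAP-catalysed acetylation of the only hydroxyl installs the C1 acetate of the target before any other hydroxyl exists.

Step 5
Reactants: 7 (3S,4S,8R)-8-ethenyl-7,7-dimethyl-1-oxaspiro[2.5]octan-4-yl acetate
Product: 8 (3S,4S,8R)-8-formyl-7,7-dimethyl-1-oxaspiro[2.5]octan-4-yl acetate
Conditions: O3, CH2Cl2, −78 °C; then PPh3, −78 °C → rt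
Reagents that add atoms: ozone [O-][O+]=O
Why: Ozonolysis with reductive work-up cleaves the only alkene to the C6 aldehyde under neutral conditions that should spare epoxide and acetate.

Step 6
Reactants: 9 (5S)-5-{[(1S,2R,5S)-5-methyl-2-(propan-2-yl)cyclohexyl]oxy}furan-2(5H)-one
Product: 11 (5S)-3-bromo-5-{[(1S,2R,5S)-5-methyl-2-(propan-2-yl)cyclohexyl]oxy}furan-2(5H)-one, via trans-dibromide 10 (not isolated)
Conditions: Br2, CH2Cl2, rt; then Et3N, 0 °C
Reagents that add atoms: bromine BrBr
Why: Anti addition of bromine followed by E1cB loss of HBr (α-deprotonation, β-bromide leaves) gives the α-bromobutenolide without touching the acetal centre.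

Step 7
Reactants: 11 (5S)-3-bromo-5-{[(1S,2R,5S)-5-methyl-2-(propan-2-yl)cyclohexyl]oxy}furan-2(5H)-one
Product: 12 (5S)-3-(2-bromoprop-2-en-1-yl)-5-{[(1S,2R,5S)-5-methyl-2-(propan-2-yl)cyclohexyl]oxy}furan-2(5H)-one
Conditions: BrZnCH2C(Br)=CH2 (made from 2,3-dibromopropene and Zn dust, THF, 0 °C), Pd(PPh3)4 (5 mol%), THF, 0 °C → rt
Reagents that add atoms: 2,3-dibromopropene C=C(Br)CBr
Why: Negishi coupling, in which zerovalent palladium should insert into the electron-poor α-bromoenoate C–Br bond faster than into the unactivated 2-bromoalkene of the allylzinc reagent.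

Step 8
Reactants: 8 (3S,4S,8R)-8-formyl-7,7-dimethyl-1-oxaspiro[2.5]octan-4-yl acetate; 12 (5S)-3-(2-bromoprop-2-en-1-yl)-5-(d-menthyloxy)furan-2(5H)-one
Product: 13 bromoallyl γ-lactone acetal diol (ring A, cyclopentane and cis-fused C7/C11 lactone acetal; C6-OH, C20-OH)
Conditions: (C5H5)2TiCl2 (2.5 equiv), Zn dust, THF, rt; then 12, then slow addition of 8, −20 °C → rt; aq. NaH2PO4
Reagents that add atoms: none
Why: Proposed new method: trivalent titanium opens the spiro-epoxide homolytically to the tertiary C10 radical (C20–O–Ti), which adds to C9 of the butenolide anti to the menthyloxy group and anti to the cis C1-acetoxy/C5-formyl groups; a second (C5H5)2TiCl reduces the α-lactone radical to a titanium enolate that adds to the neighbouring C6 aldehyde (5-exo aldol), creating quaternary C8 with its configuration fixed by the cis ring fusion, while the open transition state of the coordinatively saturated titanocene enolate should place the aldehyde oxygen exo (6-OH anti to C7); the closest known reaction types are the Nugent–RajanBabu epoxide–acrylate radical coupling and the titanocene-enolate (Reformatsky-type) aldol addition, run here in tandem as a radical–polar crossover.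

Step 9
Reactants: 13 bromoallyl γ-lactone acetal diol
Product: 14 bromoallyl δ-lactone aldehyde (C7/C20 lactone, C9-CHO)
Conditions: Et3N, DMAP (cat.), CH2Cl2, rt
Reagents that add atoms: none
Why: Translactonisation, in which the primary C20 hydroxyl attacks the activated acyloxy-acetal lactone carbonyl C7 through a six-membered transition state and the expelled hemiacetal collapses irreversibly to the C11 aldehyde and menthol.

Step 10
Reactants: 14 bromoallyl δ-lactone aldehyde
Product: 16 enone aldehyde (C8–CH2–C(=CH2)–COCH3, C9-CHO), via ethoxydiene 15 (not isolated)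
Conditions: Bu3Sn–C(OEt)=CH2, Pd(PPh3)4 (5 mol%), toluene, 90 °C; then 1 M HCl, THF, 0 °C
Reagents that add atoms: tributyl(1-ethoxyvinyl)stannane CCOC(=C)[Sn](CCCC)(CCCC)CCCC; water O
Why: Stille coupling of the 2-bromoalkene with the 1-ethoxyvinylstannane (acetyl anion equivalent) followed by mild acid hydrolysis of the 2-ethoxydiene gives the methyl enone and should leave aldehyde, acetate and lactone untouched.

Step 11
Reactants: 16 enone aldehyde
Product: 18 11-hydroxy-13-acetyl tetracycle (ring C closed; 6,11-diol), via 13-epi ketone 17 (not isolated)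
Conditions: SmI2 (2.5 equiv), HMPA, THF, −78 °C; then t-BuOH, −78 → 0 °C; then DBU, CH2Cl2, rt
Reagents that add atoms: none
Why: Single-electron transfer from SmI2 to the C11 aldehyde gives a samarium ketyl that adds to the unsubstituted terminus C12 of the tethered 2-substituted enone, and the resulting α-keto radical is reduced to a trivalent samarium enolate that is protonated at C13 (the same C11–C12 bond results if the enone is reduced first). The closest known reaction type is the SmI2 ketyl–olefin (aldehyde–enone/enoate) reductive cyclisation. Ring C closes in the 6-endo-trig mode, the only one within reach, because C12 is the sole β-carbon and 5-exo attack at the acyl-bearing C13 is electronically disfavoured. C11 is set by a chair-like transition state in which the bulky O–Sm(HMPA)n group is equatorial, anti to quaternary C10 and on the side of the enolate oxygen at C13, which gives the equatorial 11-hydroxyl; C13 is set thermodynamically, DBU epimerising the kinetic axial ketone to the equatorial acetyl, which avoids the 1,3-diaxial clash with the axial lactone carbonyl C7. The step needs carbonyl-to-alkene coupling in preference to conjugate reduction, pinacol closure or reduction of lactone and acetate, which the aprotic low-temperature conditions (proton source added only after cyclisation) and the far easier reduction of aldehyde and enone should secure.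

Step 12
Reactants: 18 11-hydroxy-13-acetyl tetracycle
Product: 19 6,11-bis(trimethylsilyl) ether of 18
Conditions: Me3SiCl, imidazole, DMF, 0 °C → rt
Reagents that add atoms: chlorotrimethylsilane C[Si](C)(C)Cl
Why: Silylation masks both secondary hydroxyls so that only the methyl ketone reacts with base in the next step.

Step 13
Reactants: 19 6,11-bis(trimethylsilyl) ether
Product: 20 enol triflate (C13–C(OTf)=CH2)
Conditions: KN(SiMe3)2, THF, −78 °C; then N-(5-chloropyridin-2-yl)bis(trifluoromethanesulfonimide), −78 °C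
Reagents that add atoms: N-(5-chloropyridin-2-yl)bis(trifluoromethanesulfonimide) O=S(=O)(N(c1ccc(Cl)cn1)S(=O)(=O)C(F)(F)F)C(F)(F)F
Why: Kinetic deprotonation at the methyl group of the ketone (the lactone has no α-hydrogen and the acetate is far less acidic) and O-triflation by the Comins reagent give the terminal enol triflate with C13 untouched.

Step 14
Reactants: 20 enol triflate
Product: 22 target CNP0421185.1, via bis(silyl ether) acrylate 21 (not isolated)
Conditions: Pd(OAc)2 (10 mol%), PPh3, CO (1 atm), MeOH, Et3N, DMF, 50 °C; then 1 M HCl, THF, 0 °C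
Reagents that add atoms: carbon monoxide [C-]#[O+]; methanol CO
Why: Palladium-catalysed methoxycarbonylation of the enol triflate (oxidative addition, CO insertion, methanolysis) installs the 2-substituted methyl acrylate, and dilute acid then cleaves both trimethylsilyl ethers.

Compound list
1 | 4,4-dimethylcyclohex-2-en-1-one | CC1(C)CCC(=O)C=C1 | starting material
2 | rac-trans-2-[(dimethylamino)methyl]-3-ethenyl-4,4-dimethylcyclohexan-1-one (Mannich base) | CN(C)C[C@@H]1C(=O)CCC(C)(C)[C@H]1C=C | intermediate
3 | rac-trans-(6-ethenyl-5,5-dimethyl-2-oxocyclohexyl)-N,N,N-trimethylmethanaminium iodide | C[N+](C)(C)C[C@@H]1C(=O)CCC(C)(C)[C@H]1C=C.[I-] | intermediate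
4 | rac-3-ethenyl-4,4-dimethyl-2-methylidenecyclohexan-1-one | C=C1C(=O)CCC(C)(C)[C@H]1C=C | intermediate
5 | rac-(1S,3R)-3-ethenyl-4,4-dimethyl-2-methylidenecyclohexan-1-ol (cis) | C=C1[C@@H](O)CCC(C)(C)[C@H]1C=C | intermediate
6 | (3S,4S,8R)-8-ethenyl-7,7-dimethyl-1-oxaspiro[2.5]octan-4-ol | C1O[C@]12[C@@H](O)CCC(C)(C)[C@H]2C=C | intermediate
7 | (3S,4S,8R)-8-ethenyl-7,7-dimethyl-1-oxaspiro[2.5]octan-4-yl acetate | C1O[C@]12[C@@H](OC(C)=O)CCC(C)(C)[C@H]2C=C | intermediate
8 | (3S,4S,8R)-8-formyl-7,7-dimethyl-1-oxaspiro[2.5]octan-4-yl acetate | C1O[C@]12[C@@H](OC(C)=O)CCC(C)(C)[C@H]2C=O | intermediate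
9 | (5S)-5-{[(1S,2R,5S)-5-methyl-2-(propan-2-yl)cyclohexyl]oxy}furan-2(5H)-one | O=C1C=C[C@@H](O[C@H]2C[C@@H](C)CC[C@@H]2C(C)C)O1 | starting material
10 | trans-3,4-dibromo-(5S)-5-(d-menthyloxy)oxolan-2-one (bromine at C4 anti to the menthyloxy group) | O=C1[C@@H](Br)[C@H](Br)[C@@H](O[C@H]2C[C@@H](C)CC[C@@H]2C(C)C)O1 | intermediate
11 | (5S)-3-bromo-5-{[(1S,2R,5S)-5-methyl-2-(propan-2-yl)cyclohexyl]oxy}furan-2(5H)-one | O=C1C(Br)=C[C@@H](O[C@H]2C[C@@H](C)CC[C@@H]2C(C)C)O1 | intermediate
12 | (5S)-3-(2-bromoprop-2-en-1-yl)-5-{[(1S,2R,5S)-5-methyl-2-(propan-2-yl)cyclohexyl]oxy}furan-2(5H)-one | O=C1C(CC(Br)=C)=C[C@@H](O[C@H]2C[C@@H](C)CC[C@@H]2C(C)C)O1 | intermediate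
13 | bromoallyl γ-lactone acetal diol: ring A (1-OAc, 4,4-Me2) trans-fused at C5–C10 to cyclopentane C5–C6–C8–C9–C10; 6-OH; C8 bears CH2C(Br)=CH2; γ-lactone C8–C7(=O)–O–C11H(O-d-menthyl)–C9 cis-fused; C10 bears CH2OH (C20); C1, C5, C6, C8, C9, C10 as in 22, C11 (S) | OC[C@@]12[C@@H](OC(C)=O)CCC(C)(C)[C@H]1[C@H](O)[C@@]1(CC(Br)=C)C(=O)O[C@H](O[C@H]3C[C@@H](C)CC[C@@H]3C(C)C)[C@@H]21 | intermediate
14 | bromoallyl δ-lactone aldehyde: as 13 but lactone C8–C7(=O)–O–C20–C10 and C9 bears CHO (C11); C1, C5, C6, C8, C9, C10 as in 22 | O=C[C@@H]1[C@]2(CC(Br)=C)C(=O)OC[C@]13[C@@H](OC(C)=O)CCC(C)(C)[C@H]3[C@@H]2O | intermediate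
15 | ethoxydiene: as 14 with C8–CH2–C(=CH2)–C(OEt)=CH2 | O=C[C@@H]1[C@]2(CC(=C)C(=C)OCC)C(=O)OC[C@]13[C@@H](OC(C)=O)CCC(C)(C)[C@H]3[C@@H]2O | intermediate
16 | enone aldehyde: as 14 with C8–CH2–C(=CH2)–C(=O)CH3 | O=C[C@@H]1[C@]2(CC(=C)C(C)=O)C(=O)OC[C@]13[C@@H](OC(C)=O)CCC(C)(C)[C@H]3[C@@H]2O | intermediate
17 | 13-epi ketone: tetracycle with ring C closed, 11-OH as in 22, acetyl at C13 axial (13-epimer of 18) | CC(=O)[C@H]1C[C@H](O)[C@@H]2[C@]3(C1)C(=O)OC[C@]21[C@@H](OC(C)=O)CCC(C)(C)[C@H]1[C@@H]3O | intermediate
18 | 11-hydroxy-13-acetyl tetracycle: target skeleton with acetyl in place of the acrylate at C13; all stereocentres as in 22 | CC(=O)[C@@H]1C[C@H](O)[C@@H]2[C@]3(C1)C(=O)OC[C@]21[C@@H](OC(C)=O)CCC(C)(C)[C@H]1[C@@H]3O | intermediate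
19 | 6,11-bis(trimethylsilyl) ether of 18 | CC(=O)[C@@H]1C[C@H](O[Si](C)(C)C)[C@@H]2[C@]3(C1)C(=O)OC[C@]21[C@@H](OC(C)=O)CCC(C)(C)[C@H]1[C@@H]3O[Si](C)(C)C | intermediate
20 | enol triflate: as 19 with C13–C(OSO2CF3)=CH2 | C=C(OS(=O)(=O)C(F)(F)F)[C@@H]1C[C@H](O[Si](C)(C)C)[C@@H]2[C@]3(C1)C(=O)OC[C@]21[C@@H](OC(C)=O)CCC(C)(C)[C@H]1[C@@H]3O[Si](C)(C)C | intermediate
21 | 6,11-bis(trimethylsilyl) ether of the target | C=C(C(=O)OC)[C@@H]1C[C@H](O[Si](C)(C)C)[C@@H]2[C@]3(C1)C(=O)OC[C@]21[C@@H](OC(C)=O)CCC(C)(C)[C@H]1[C@@H]3O[Si](C)(C)C | intermediate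
22 | CNP0421185.1, (1S,5R,6S,8S,9S,10S,11S,13S) in the locants of remark 1 | C=C(C(=O)OC)[C@@H]1C[C@H](O)[C@@H]2[C@]3(C1)C(=O)OC[C@]21[C@@H](OC(C)=O)CCC(C)(C)[C@H]1[C@@H]3O | target

Total step count: 14. Longest linear sequence: 12 steps (steps 1–5 and 8–14); the butenolide branch (steps 6–7) joins at step 8.

Steps most likely to fail

1. Step 8 (proposed new method). The titanium enolate may be protonated before it adds to the aldehyde, the β,γ-epoxy aldehyde may suffer base- or Lewis-acid-induced epoxide opening or epimerisation at C5, and the facial selectivity at C6 may be poor.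

2. Step 11 (key step). Conjugate reduction of the enone, pinacol-type closure onto the ketone carbonyl or poor facial selectivity at C11 may compete. The fallback sets out from 16 and comes back at 18 and makes no new compound (F0). The ketyl is generated catalytically by proton-coupled electron transfer (Ir(ppy)2(dtbbpy)PF6 cat., Hantzsch ester, diphenyl phosphate, MeCN, blue light). It adds to C12 in the same 6-endo mode, and the α-keto radical is quenched by hydrogen-atom transfer and not through a samarium enolate. DBU then equilibrates C13.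

3. Step 3. The resolution may be slow or poorly selective, because the reactive conformer needs a 1,3-diaxial hydroxyl/vinyl arrangement next to the alkene. The fallback sets out from 5 and comes back at 6. Candida antarctica lipase B with vinyl acetate acylates the (1R,3S)-enantiomer to the acetate F2 and leaves the (1S,3R)-alcohol F1. F1 is epoxidised syn to the hydroxyl with VO(acac)2 and t-BuOOH to give 6.

Further compounds
F1 | step 3 | (1S,3R)-3-ethenyl-4,4-dimethyl-2-methylidenecyclohexan-1-ol (single enantiomer) | C=C1[C@@H](O)CCC(C)(C)[C@H]1C=C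
F2 | step 3 | (1R,3S)-3-ethenyl-4,4-dimethyl-2-methylidenecyclohexyl acetate | C=C1[C@H](OC(C)=O)CCC(C)(C)[C@@H]1C=C
F0 | step 11 | none | none
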